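**Retrosynthetic overview**

1. Feature: in the cyclobutane, C1 and C3 each carry a 3,4-dimethoxyphenyl group (cis to one another) and are 1,3-related and doubly benzylic. C2 (acyl trans to both aryls) and C4 (acyl cis to both aryls) lie between them, and a mirror plane through C2 and C4 makes the target achiral, so only relative configuration has to be set.
2. Joining C1 to C3 in thought gives a bicyclo[1.1.0]butane whose C1/C3 pair is the two sp carbons of bis(3,4-dimethoxyphenyl)acetylene and whose C2 and C4 are two tert-butoxycarbonylcarbene carbons.
3. Disconnections, last to first: the two imide N–C(=O) bonds; the two C–H bonds at C1 and C3 (hydrogenolysis of C1–C3); C4–C1 and C4–C3 (carbene plus cyclopropene); C2–C1 and C2–C3 (carbene plus alkyne); the two aryl–alkyne bonds (Sonogashira).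
4. Ring order: cyclopropene ring, then the second three-membered ring (bicyclobutane), then the cyclobutane is uncovered by cutting the shared C1–C3 bond; the two dihydropyridinone rings arrive preformed in the last step.
5. Stereochemistry: an exo,endo diester places the two acyl groups trans, and syn delivery of H2 places the two aryls cis.

Key step: step 3

**Route**

Step 1
Reactants: 1 4-iodo-1,2-dimethoxybenzene (2 equiv); 2 ethynyltrimethylsilane
Product: 5 1,2-bis(3,4-dimethoxyphenyl)ethyne, via silylalkyne 3 (not isolated), via terminal alkyne 4 (not isolated)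
Conditions: PdCl2(PPh3)2 (5 mol %), CuI (10 mol %), DBU (6 equiv), H2O (0.5 equiv per Si), MeCN, rt to 60 °C
Reagents that add atoms: none
Why: One-pot double Sonogashira coupling, in which the electron-rich aryl iodide couples with the silylalkyne, DBU/water removes silicon in the flask, and the freed terminal alkyne couples with the second aryl iodide.

Step 2
Reactants: 5 1,2-bis(3,4-dimethoxyphenyl)ethyne; 6 tert-butyl diazoacetate
Product: 7 tert-butyl 2,3-bis(3,4-dimethoxyphenyl)cycloprop-2-ene-1-carboxylate
Conditions: Rh2(OAc)4 (1 mol %), CH2Cl2, rt, 6 (1.2 equiv) added by syringe pump over 10 h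
Reagents that add atoms: none
Why: Rhodium-carbene [2+1] cyclopropenation of an alkyne, with slow addition keeping carbene dimerisation down; the new ring carbon carries two identical ring neighbours and is no stereocentre.

Step 3
Reactants: 7 tert-butyl 2,3-bis(3,4-dimethoxyphenyl)cycloprop-2-ene-1-carboxylate; 6 tert-butyl diazoacetate
Product: 8 di-tert-butyl (2-exo,4-endo)-1,3-bis(3,4-dimethoxyphenyl)bicyclo[1.1.0]butane-2,4-dicarboxylate
Conditions: Rh2(OAc)4 (2 mol %), CH2Cl2, 0 °C to rt, 6 (2.5 equiv) added by syringe pump over 12 h; chromatography on basic alumina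
Reagents that add atoms: none
Why: Rh2(OAc)4 extrudes N2 from 6 to give an electrophilic rhodium carbene, which adds in one concerted, asynchronous [2+1] step across the strained, aryl-conjugated C=C of 7 and so forms both bonds from the new wingtip carbon to the two aryl-bearing carbons. The closest known reaction type is the metal-catalysed addition of a diazoacetate to a 1,2-diarylcycloprop-2-ene-1-carboxylate, which gives a 1,3-diarylbicyclobutane-2,4-dicarboxylate. The second three-membered ring is closed by this intermolecular [2+1] cycloaddition onto a bond of the existing ring, so the four-membered perimeter of 8 is already the target ring. The one new stereocentre, the wingtip carbon, is set by sterics in two ways: the carbene comes to the face of 7 opposite the ester on the saturated ring carbon (that ester becomes exo), and its own tert-butoxycarbonyl group turns away from the pair of bridgehead aryls toward the small endo hydrogen of the other wingtip (it becomes endo). The step needs the exo,endo diester over the exo,exo one and carbene transfer to the cyclopropene over arene addition or carbene dimerisation; the bulk of the tert-butyl ester, the strain of the cyclopropene π bond and slow addition of 6 should secure these. Compound 8 is kept away from acid, because its electron-rich central bond is easily protonated.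

Step 4
Reactants: 8 di-tert-butyl (2-exo,4-endo)-1,3-bis(3,4-dimethoxyphenyl)bicyclo[1.1.0]butane-2,4-dicarboxylate
Product: 9 di-tert-butyl (1α,2α,3β,4α)-2,4-bis(3,4-dimethoxyphenyl)cyclobutane-1,3-dicarboxylate (meso; aryls cis; the C1 ester cis to both aryls, the C3 ester trans to both)
Conditions: H2 (1 atm), Pd/C (10 %), EtOAc, rt, stopped after uptake of 1 equiv
Reagents that add atoms: none
Why: Catalytic hydrogenolysis of the central bicyclobutane bond, the most strained and only doubly benzylic bond, should stop at the cyclobutane; both hydrogens come from the catalyst surface to one face, so the two new aryl-bearing stereocentres are cis, and because the wingtip esters already lie on opposite faces either face of delivery gives the same meso diastereomer.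

Step 5
Reactants: 9 di-tert-butyl (1α,2α,3β,4α)-2,4-bis(3,4-dimethoxyphenyl)cyclobutane-1,3-dicarboxylate
Product: 10 (1α,2α,3β,4α)-2,4-bis(3,4-dimethoxyphenyl)cyclobutane-1,3-dicarboxylic acid
Conditions: CF3CO2H/CH2Cl2 (1:3), 0 °C to rt
Reagents that add atoms: none
Why: Acid-promoted cleavage of the tert-butyl esters with loss of isobutene (dilute and cold so that the alkene escapes and does not alkylate the dimethoxyaryl rings); no base is present, so the crowded α-carbon is not epimerised.

Step 6
Reactants: 10 (1α,2α,3β,4α)-2,4-bis(3,4-dimethoxyphenyl)cyclobutane-1,3-dicarboxylic acid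
Product: 11 (1α,2α,3β,4α)-2,4-bis(3,4-dimethoxyphenyl)cyclobutane-1,3-dicarbonyl dichloride
Conditions: (COCl)2 (3 equiv), DMF (cat.), CH2Cl2, 0 °C to rt; evaporated and used crude
Reagents that add atoms: oxalyl chloride, O=C(Cl)C(=O)Cl
Why: DMF-catalysed acid chloride formation with oxalyl chloride is base-free, so no ketene forms, and the trans-1,3 acids cannot close to a cyclic anhydride.

Step 7
Reactants: 11 (1α,2α,3β,4α)-2,4-bis(3,4-dimethoxyphenyl)cyclobutane-1,3-dicarbonyl dichloride; 12 5,6-dihydropyridin-2(1H)-one (2.3 equiv)
Product: 14 1,1'-[(1α,2α,3β,4α)-2,4-bis(3,4-dimethoxyphenyl)cyclobutane-1,3-dicarbonyl]bis(5,6-dihydropyridin-2(1H)-one) (target), via lithium lactamate 13 (not isolated)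
Conditions: 12, n-BuLi (2.2 equiv), THF, −78 °C, 30 min; then 11 in THF, −78 to −40 °C; cold NH4Cl (aq) quench
Reagents that add atoms: none
Why: N-acylation of a lithium lactamate by an acid chloride (imide formation); the weakly basic amidate at low temperature with no excess base should acylate both carbonyls without enolising the α-carbons.

**Compound list**

1 | 4-iodo-1,2-dimethoxybenzene | COc1ccc(I)cc1OC | starting material
2 | ethynyltrimethylsilane | C#C[Si](C)(C)C | starting material
3 | [(3,4-dimethoxyphenyl)ethynyl]trimethylsilane | COc1ccc(C#C[Si](C)(C)C)cc1OC | intermediate (not isolated)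
4 | 4-ethynyl-1,2-dimethoxybenzene | COc1ccc(C#C)cc1OC | intermediate (not isolated)
5 | 1,2-bis(3,4-dimethoxyphenyl)ethyne | COc1ccc(C#Cc2ccc(OC)c(OC)c2)cc1OC | intermediate
6 | tert-butyl diazoacetate | CC(C)(C)OC(=O)C=[N+]=[N-] | starting material
7 | tert-butyl 2,3-bis(3,4-dimethoxyphenyl)cycloprop-2-ene-1-carboxylate | CC(C)(C)OC(=O)C1C(c2ccc(OC)c(OC)c2)=C1c1ccc(OC)c(OC)c1 | intermediate
8 | di-tert-butyl (2-exo,4-endo)-1,3-bis(3,4-dimethoxyphenyl)bicyclo[1.1.0]butane-2,4-dicarboxylate | CC(C)(C)OC(=O)[C@@H]1[C@@]2(c3ccc(OC)c(OC)c3)[C@@H](C(=O)OC(C)(C)C)[C@@]12c1ccc(OC)c(OC)c1 | intermediate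
9 | di-tert-butyl (1α,2α,3β,4α)-2,4-bis(3,4-dimethoxyphenyl)cyclobutane-1,3-dicarboxylate | COc1ccc([C@H]2[C@H](C(=O)OC(C)(C)C)[C@@H](c3ccc(OC)c(OC)c3)[C@H]2C(=O)OC(C)(C)C)cc1OC | intermediate
10 | (1α,2α,3β,4α)-2,4-bis(3,4-dimethoxyphenyl)cyclobutane-1,3-dicarboxylic acid | COc1ccc([C@H]2[C@H](C(=O)O)[C@@H](c3ccc(OC)c(OC)c3)[C@H]2C(=O)O)cc1OC | intermediate
11 | (1α,2α,3β,4α)-2,4-bis(3,4-dimethoxyphenyl)cyclobutane-1,3-dicarbonyl dichloride | COc1ccc([C@H]2[C@H](C(=O)Cl)[C@@H](c3ccc(OC)c(OC)c3)[C@H]2C(=O)Cl)cc1OC | intermediate
12 | 5,6-dihydropyridin-2(1H)-one | O=C1C=CCCN1 | starting material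
13 | lithium 6-oxo-3,6-dihydro-2H-pyridin-1-ide (lithium lactamate) | [Li+].O=C1C=CCC[N-]1 | intermediate (not isolated)
14 | 1,1'-[(1α,2α,3β,4α)-2,4-bis(3,4-dimethoxyphenyl)cyclobutane-1,3-dicarbonyl]bis(5,6-dihydropyridin-2(1H)-one) | COc1ccc([C@H]2[C@H](C(=O)N3CCC=CC3=O)[C@@H](c3ccc(OC)c(OC)c3)[C@H]2C(=O)N2CCC=CC2=O)cc1OC | target

**Step count**

Total steps: 7. Longest linear sequence: 7 steps (1 and 2 to 14).

**Steps most likely to fail**

1. Step 3. The risk is poor exo/endo discrimination at the new wingtip carbon: if the carbene ester turns toward the bridgehead aryls, the exo,exo diester forms, and after hydrogenolysis its acyl groups would be cis. Fallback: setting out from 7, the carbene addition is run without regard to this ratio. The wrong isomer, di-tert-butyl (2-exo,4-exo)-1,3-bis(3,4-dimethoxyphenyl)bicyclo[1.1.0]butane-2,4-dicarboxylate F1, is separated on basic alumina. It is then equilibrated with KOtBu (0.2 equiv) in t-BuOH/THF at rt, an alkoxide epimerisation of the wingtip C–H next to the ester, with the matching alkoxide so that no transesterification occurs. The exo,endo isomer is separated from the equilibrium mixture and F1 is recycled. The equilibrium position is not known in advance. The detour comes back to the route at 8.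

2. Step 4. The risks are cleavage of a second ring bond, loss of syn delivery through a surface-bound benzylic species that inverts before the second hydrogen arrives, or acid-induced opening of the bicyclobutane on the catalyst support. Fallback: ionic hydrogenation, setting out from 8. Et3SiH (3 equiv) in CH2Cl2 is treated with CF3CO2H from −20 °C to rt. Protonation of the electron-rich central bond at one bridgehead gives a cyclobutyl cation stabilised by the 3,4-dimethoxyphenyl group. The silane should reduce it from the face away from the transannular aryl group, so the aryls again end cis. Continued exposure to CF3CO2H cleaves both tert-butyl esters. The detour comes back to the route at 10 and forms no compound outside the list (F0).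

3. Step 7. The risks are epimerisation of the carbonyl-bearing ring carbons through ketene formation or enolisation by the basic lactamate, and incomplete acylation at the acid chloride flanked by two cis aryls. Fallback: base-free acylation, setting out from 12. The lactam is silylated (Me3SiCl, Et3N, toluene, rt) to 1-(trimethylsilyl)-5,6-dihydropyridin-2(1H)-one F2. F2 (2.5 equiv) is heated with 11 in toluene at 60–80 °C; acylation at nitrogen expels Me3SiCl and no metal amide is present at any time. The detour comes back to the route at 14.

**Further compounds**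

F1 | step 3 | di-tert-butyl (2-exo,4-exo)-1,3-bis(3,4-dimethoxyphenyl)bicyclo[1.1.0]butane-2,4-dicarboxylate | CC(C)(C)OC(=O)[C@@H]1[C@@]2(c3ccc(OC)c(OC)c3)[C@H](C(=O)OC(C)(C)C)[C@@]12c1ccc(OC)c(OC)c1
F0 | step 4 | none | none
F2 | step 7 | 1-(trimethylsilyl)-5,6-dihydropyridin-2(1H)-one | C[Si](C)(C)N1CCC=CC1=O
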